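**Retrosynthetic overview**

1. The benzyl ether is removed last. Before that, the lactone C–O bond of the coumarin ring is closed by carboxylic-acid-directed C–H lactonisation, so the A ring carries no oxygen at that carbon until the end.
2. The biaryl bond (coumarin C4–C4a) comes from Pd-catalysed C2–H arylation of a benzofuran-3-carboxylate with an 8-bromochroman. The furan ring is made separately from a salicylaldehyde and ethyl diazoacetate.
3. The feature behind the key step lies in the dihydropyran ring: its O1 and C4 sit on two neighbouring aromatic carbons next to the methoxy-bearing carbon, and O1–C(CH3)2–CH2–C4 is the atom string of a β-lactone. The ring is therefore made by two-atom ring expansion of 4,4-dimethyloxetan-2-one, through insertion of 3-methoxybenzyne into its O–C(=O) bond, followed by C4=O → CH2.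
4. Order of ring formation: oxetanone (four-membered) → pyranone/pyran ring by expansion on the aryne; furan ring (separate branch); coumarin lactone ring last.

Key step: step 2

Assumption: the target has no stereocentre (C2 of the pyran carries two methyl groups, all other ring atoms are aromatic), so no stereocontrol is needed; compounds 1, 3, 9 and 10 are taken as purchased.

**Route**

Step 1
Reactants: 1 3-hydroxy-3-methylbutanoic acid
Product: 2 4,4-dimethyloxetan-2-one
Conditions: PhSO2Cl (2 equiv), pyridine, 0–5 °C; distillation
Reagents that add atoms: none
Why: β-lactonisation by carboxyl activation: the mixed sulfonic–carboxylic anhydride should be attacked 4-exo-trig by the tertiary hydroxyl, helped by the gem-dimethyl effect; no stereocentre is formed.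

Step 2
Reactants: 3 3-methoxy-2-(trimethylsilyl)phenyl trifluoromethanesulfonate; 2 4,4-dimethyloxetan-2-one (3 equiv)
Product: 6 5-methoxy-2,2-dimethylchroman-4-one, via 3-methoxybenzyne 4 (not isolated), via aryl-anion oxetanonium zwitterion 5 (not isolated)
Conditions: CsF (3 equiv), MeCN, 23 → 60 °C, slow addition of 3 to 2 and CsF
Reagents that add atoms: none
Why: Proposed new method: fluoride-induced 1,2-elimination of 3 should give aryne 4, the ring oxygen of the strained lactone 2 adds to C1 (the aryne carbon remote from OMe) to give zwitterion 5, and the carbanion at C2 then attacks the acyl carbon of the acyloxonium unit so that the acyl group moves from oxygen to carbon and the two aryne carbons stand inserted in the former O–C(=O) bond. The closest known reactions are the insertion of arynes into the N–C(=O) bond of β-lactams (ring expansion to 2,3-dihydroquinolin-4-ones) and into the O–C(=O) bond of carboxylic acids (o-hydroxyaryl ketones and, from 3-methylbut-2-enoic acid, 2,2-dimethylchroman-4-ones); the same σ-insertion into a β-lactone has not been shown. The pyranone ring is not closed from an open chain but arises by two-atom ring expansion of the oxetanone: the ring-forming bond C4–C4a comes from addition of the aryl carbanion to the lactone carbonyl through a four-membered tetrahedral intermediate that collapses with O–acyl cleavage, driven by loss of about 23 kcal/mol of ring strain. No stereocentre is formed. The selectivity needed is regiochemical (O on the carbon meta to OMe, C=O on the carbon ortho to it) and it is secured by the inductively withdrawing methoxy group beside the triple bond, which distorts the aryne so that nucleophiles attack the remote carbon and the charge builds up next to the C–OMe bond; the excess of 2 and the slow release of 4 are meant to let the weakly nucleophilic lactone win over fluoride and over aryne self-reaction.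

Step 3
Reactants: 6 5-methoxy-2,2-dimethylchroman-4-one
Product: 7 5-methoxy-2,2-dimethylchroman
Conditions: Et3SiH (4 equiv), TFA, CH2Cl2, 0 °C → rt
Reagents that add atoms: none
Why: ionic hydrogenation of an electron-rich aryl ketone: the protonated ketone and then the benzylic cation stabilised by the two ortho oxygens should each take hydride from the silane, and the tertiary alkyl aryl ether is stable to TFA.

Step 4
Reactants: 7 5-methoxy-2,2-dimethylchroman
Product: 8 8-bromo-5-methoxy-2,2-dimethylchroman
Conditions: NBS (1.0 equiv), MeCN, −20 → 0 °C
Reagents that add atoms: N-bromosuccinimide, O=C1CCC(=O)N1Br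
Why: electrophilic aromatic bromination: C8 is para to OMe and ortho only to the tied-back ring oxygen, while C6 is shielded by the O-methyl group that lies in the ring plane on its side, so the 8-bromide is expected as the main isomer.

Step 5
Reactants: 9 4-(benzyloxy)-2-hydroxybenzaldehyde; 10 ethyl diazoacetate
Product: 12 ethyl 6-(benzyloxy)benzofuran-3-carboxylate, via 2-hydroxy-2,3-dihydrobenzofuran hemiacetal 11 (not isolated)
Conditions: HBF4·OEt2 (10 mol%), CH2Cl2, rt; then conc. H2SO4 (cat.), rt
Reagents that add atoms: none
Why: acid-catalysed addition of the diazo ester to the aldehyde with 1,2-aryl shift and loss of N2 should give the α-formyl arylacetate, which the phenol traps as hemiacetal 11 and which dehydrates to the aromatic benzofuran; the two stereocentres of 11 are lost again.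

Step 6
Reactants: 8 8-bromo-5-methoxy-2,2-dimethylchroman; 12 ethyl 6-(benzyloxy)benzofuran-3-carboxylate
Product: 13 ethyl 6-(benzyloxy)-2-(5-methoxy-2,2-dimethylchroman-8-yl)benzofuran-3-carboxylate
Conditions: Pd(OAc)2 (5 mol%), PCy3·HBF4 (10 mol%), PivOH (30 mol%), K2CO3 (2 equiv), DMA, 110 °C
Reagents that add atoms: none
Why: Pd-catalysed direct C–H arylation by concerted metalation–deprotonation at C2, the only furan C–H, which is acidified by the ring oxygen and the 3-ester.

Step 7
Reactants: 13 ethyl 6-(benzyloxy)-2-(5-methoxy-2,2-dimethylchroman-8-yl)benzofuran-3-carboxylate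
Product: 14 6-(benzyloxy)-2-(5-methoxy-2,2-dimethylchroman-8-yl)benzofuran-3-carboxylic acid
Conditions: LiOH·H2O (5 equiv), THF/MeOH/H2O, 60 °C; then 1 M HCl
Reagents that add atoms: lithium hydroxide, [Li+].[OH-]
Why: saponification of the ethyl ester; the aryl ethers and the chroman ring are inert to aqueous base.

Step 8
Reactants: 14 6-(benzyloxy)-2-(5-methoxy-2,2-dimethylchroman-8-yl)benzofuran-3-carboxylic acid
Product: 15 9-(benzyloxy)-3-methoxycoumestan with the 2,2-dimethyl-3,4-dihydro-2H-pyran ring fused at C1 (O) and C2 (CH2) (the O-benzyl ether of the target)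
Conditions: Cu(OAc)2 (10 mol%), (PhCO2)2 (1.3 equiv), HFIP, 75 °C
Reagents that add atoms: none
Why: carboxylate-directed dehydrogenative C(sp2)–H lactonisation of a biaryl-2-carboxylic acid (copper/peroxide, six-membered C–O closure): the only C–H ortho to the biaryl bond is C7–H of the chroman, because the other ortho position carries the ring oxygen, so the lactone oxygen can only go to the required carbon.

Step 9
Reactants: 15 O-benzyl ether of the target
Product: 16 target CNP0304440.0 (9-hydroxy-3-methoxycoumestan with the 2,2-dimethyl-3,4-dihydro-2H-pyran ring fused at C1 (O) and C2 (CH2))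
Conditions: H2 (1 atm), 10% Pd/C, THF/EtOAc, rt
Reagents that add atoms: none
Why: hydrogenolysis of the benzyl aryl ether; the coumestan core is fully aromatic and the lactone should not be reduced under these conditions.

**Compound list**

1 | 3-hydroxy-3-methylbutanoic acid | CC(C)(O)CC(=O)O | starting material
2 | 4,4-dimethyloxetan-2-one | CC1(C)CC(=O)O1 | intermediate
3 | 3-methoxy-2-(trimethylsilyl)phenyl trifluoromethanesulfonate | COc1cccc(OS(=O)(=O)C(F)(F)F)c1[Si](C)(C)C | starting material
4 | 3-methoxybenzyne (1,2-didehydro-3-methoxybenzene; not isolated) | COC1=CC=CC#C1 | intermediate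
5 | zwitterion from O-attack of 2 on C1 of 4: 4,4-dimethyl-2-oxooxetan-1-ium carrying on O the 3-methoxyphenyl-2-ide (not isolated) | COc1cccc([O+]2C(=O)CC2(C)C)[c-]1 | intermediate
6 | 5-methoxy-2,2-dimethylchroman-4-one | COc1cccc2OC(C)(C)CC(=O)c12 | intermediate
7 | 5-methoxy-2,2-dimethylchroman | COc1cccc2OC(C)(C)CCc12 | intermediate
8 | 8-bromo-5-methoxy-2,2-dimethylchroman | COc1ccc(Br)c2OC(C)(C)CCc12 | intermediate
9 | 4-(benzyloxy)-2-hydroxybenzaldehyde | O=Cc1ccc(OCc2ccccc2)cc1O | starting material
10 | ethyl diazoacetate | CCOC(=O)C=[N+]=[N-] | starting material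
11 | ethyl 6-(benzyloxy)-2-hydroxy-2,3-dihydrobenzofuran-3-carboxylate (racemic mixture of diastereomers; not isolated) | CCOC(=O)C1C(O)Oc2cc(OCc3ccccc3)ccc12 | intermediate
12 | ethyl 6-(benzyloxy)benzofuran-3-carboxylate | CCOC(=O)c1coc2cc(OCc3ccccc3)ccc12 | intermediate
13 | ethyl 6-(benzyloxy)-2-(5-methoxy-2,2-dimethylchroman-8-yl)benzofuran-3-carboxylate | CCOC(=O)c1c(-c2ccc(OC)c3CCC(C)(C)Oc23)oc2cc(OCc3ccccc3)ccc12 | intermediate
14 | 6-(benzyloxy)-2-(5-methoxy-2,2-dimethylchroman-8-yl)benzofuran-3-carboxylic acid | OC(=O)c1c(-c2ccc(OC)c3CCC(C)(C)Oc23)oc2cc(OCc3ccccc3)ccc12 | intermediate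
15 | O-benzyl ether of the target (9-benzyloxy-3-methoxycoumestan with the dimethyldihydropyran ring at C1/C2) | COc1cc2oc(=O)c3c4ccc(OCc5ccccc5)cc4oc3c2c2c1CCC(C)(C)O2 | intermediate
16 | target CNP0304440.0 | COc1cc2oc(=O)c3c4ccc(O)cc4oc3c2c2c1CCC(C)(C)O2 | target

**Step count and risks**

Total step count: 9. Longest linear sequence: 8 steps (1 → 2 → 6 → 7 → 8 → 13 → 14 → 15 → 16; the benzofuran ester 12 comes from a one-step side branch).

Step 2 (proposed new method). What may go wrong is the competition for the aryne: the lactone is a weak, neutral O-nucleophile, so the aryne may be consumed by fluoride or by self-reaction, or the lactone may be opened by fluoride before it is arylated. The fallback keeps a ring expansion but uses known chemistry, a one-atom oxygen insertion. It does not branch from a numbered compound of the route: it sets out from purchased 4-methoxyindan-1-one F1 and comes back at compound 7. Baeyer–Villiger oxidation of 4-methoxyindan-1-one F1 (m-CPBA, TFA, CH2Cl2) with aryl migration should expand the cyclopentanone to the six-membered lactone 5-methoxychroman-2-one F2. Methylmagnesium bromide (3 equiv, THF) then opens the lactone to the diol 2-(3-hydroxy-3-methylbutyl)-3-methoxyphenol F3. p-TsOH (toluene, 80 °C) closes the same six-membered ring again by attack of the phenol on the tertiary cation, which gives 7; the route continues with step 4.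

Step 8. What may go wrong is over-oxidation of the very electron-rich rings: intermolecular benzoyloxylation, or hydrogen abstraction at the benzylic CH2 groups of the chroman and the benzyl ether, instead of the intramolecular C–O closure. The fallback puts the oxygen on before the rings are joined and closes the lactone by acyl substitution; it sets out from compound 7 and comes back at compound 15. Iridium-catalysed C–H borylation of 7 ([Ir(OMe)(cod)]2, dtbpy, B2pin2, 80 °C) should go to C7, the only C–H without an ortho substituent, and give 2-(5-methoxy-2,2-dimethylchroman-7-yl)-4,4,5,5-tetramethyl-1,3,2-dioxaborolane F4. Oxidation (NaBO3, THF/H2O) gives 5-methoxy-2,2-dimethylchroman-7-ol F5. Bromination ortho to the hydroxyl, on the side of the ring oxygen (NBS, CH2Cl2, −78 °C), gives 8-bromo-5-methoxy-2,2-dimethylchroman-7-ol F6. Palladium-catalysed coupling of F6 with 12 under the conditions of step 6 (3 equiv K2CO3) then joins the rings, and the phenoxide closes the lactone on the neighbouring ethyl ester in the same pot, which gives 15.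

Step 6. What may go wrong is slow oxidative addition of the electron-rich, ortho-oxygenated bromide, so that protodebromination and homocoupling outrun the C–H arylation at the hindered C2 position. The fallback replaces the C–H arylation by a Suzuki–Miyaura coupling of two pre-functionalised partners; it sets out from compounds 8 and 12 and comes back at compound 13. Miyaura borylation of 8 (B2pin2, PdCl2(dppf), KOAc, dioxane, 90 °C) gives 2-(5-methoxy-2,2-dimethylchroman-8-yl)-4,4,5,5-tetramethyl-1,3,2-dioxaborolane F7. Magnesiation of 12 at C2 (TMPMgCl·LiCl, THF, −40 °C) and quenching with 1,2-dibromotetrachloroethane gives ethyl 6-(benzyloxy)-2-bromobenzofuran-3-carboxylate F8. Coupling of F7 with F8 (Pd(OAc)2, SPhos, K3PO4, toluene/H2O, 80 °C) gives 13.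

**Further compounds**

F1 | step 2 | 4-methoxyindan-1-one (purchased starting material of the fallback) | COc1cccc2C(=O)CCc12
F2 | step 2 | 5-methoxychroman-2-one | COc1cccc2OC(=O)CCc12
F3 | step 2 | 2-(3-hydroxy-3-methylbutyl)-3-methoxyphenol | COc1cccc(O)c1CCC(C)(C)O
F4 | step 8 | 2-(5-methoxy-2,2-dimethylchroman-7-yl)-4,4,5,5-tetramethyl-1,3,2-dioxaborolane | COc1cc(B2OC(C)(C)C(C)(C)O2)cc2OC(C)(C)CCc12
F5 | step 8 | 5-methoxy-2,2-dimethylchroman-7-ol | COc1cc(O)cc2OC(C)(C)CCc12
F6 | step 8 | 8-bromo-5-methoxy-2,2-dimethylchroman-7-ol | COc1cc(O)c(Br)c2OC(C)(C)CCc12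
F7 | step 6 | 2-(5-methoxy-2,2-dimethylchroman-8-yl)-4,4,5,5-tetramethyl-1,3,2-dioxaborolane | COc1ccc(B2OC(C)(C)C(C)(C)O2)c2OC(C)(C)CCc12
F8 | step 6 | ethyl 6-(benzyloxy)-2-bromobenzofuran-3-carboxylate | CCOC(=O)c1c(Br)oc2cc(OCc3ccccc3)ccc12
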